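The oxolane ring (O1, C2–C5) is traced back to an all-trans cyclobutane in which C2 and C5 are still bonded to each other, and O1 is inserted between them. The step exploits two features: C2 and C5 are both benzylic and para to a free phenol OH, and the molecule has twofold symmetry. Two-electron oxidation breaks the strained diaryl C–C bond to a bis(p-quinone methide). Water adds once, the new carbinol closes on the second methide, and C3/C4 dictate C2/C5. The precursor, a 1,2-bis(acetoxymethyl)-3,4-bis(syringyl)cyclobutane, comes from sinapic acid by a [2+2] photocycloaddition across a threitol tether, the only purchased chirality.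

Key step: step 6

Assumption: the route is written for the tether enantiomer that favours the (1S,2S,3R,4R) cyclobutane. In a crown-like ten-membered dilactone the torsions about the tether C4–C5 bond and the cyclobutane C1–C2 bond should be coupled; the two enantiomers of the diol are equally available.

Step 1
Reactants: 1 sinapic acid
Product: 2 (E)-3-(4-acetoxy-3,5-dimethoxyphenyl)prop-2-enoic acid (O-acetylsinapic acid)
Conditions: Ac2O, pyridine, 0 °C to rt; aqueous work-up
Reagents that add atoms: acetic anhydride, CC(=O)OC(C)=O
Why: Acetylation of the phenol (nucleophilic acyl substitution) masks the easily oxidised, triplet-quenching OH for the photochemical step, and any mixed anhydride at the acid is hydrolysed on aqueous work-up.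

Step 2
Reactants: 2 O-acetylsinapic acid (2 equiv), 3 trans-2,2-dimethyl-1,3-dioxolane-4,5-dimethanol (2,3-O-isopropylidenethreitol), as the enantiomer that leads to the (1S,2S,3R,4R) cyclobutane
Product: 4 (trans-2,2-dimethyl-1,3-dioxolane-4,5-diyl)bis(methylene) bis[(E)-3-(4-acetoxy-3,5-dimethoxyphenyl)prop-2-enoate]
Conditions: DCC, DMAP (cat.), CH2Cl2, 0 °C to rt
Reagents that add atoms: none
Why: Twofold Steglich esterification of the two unhindered primary alcohols, which touches neither the tether stereocentres nor the E-alkenes nor the aryl acetates.

Step 3
Reactants: 4 tethered bis(O-acetylsinapate)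
Product: 5 ten-membered dilactone in which (1S,2S,3R,4R)-3,4-bis(4-acetoxy-3,5-dimethoxyphenyl)cyclobutane-1,2-dicarboxylic acid (all-trans, delta-truxinate type) is esterified at both carboxyls by O1 and O4 of 2,3-O-isopropylidenethreitol
Conditions: [Ir(dF(CF3)ppy)2(dtbbpy)]PF6 (1 mol%), degassed MeCN (5 mM), blue LEDs (450 nm), rt
Reagents that add atoms: none
Why: Intramolecular [2+2] photocycloaddition of a tethered dicinnamate under triplet energy transfer: the tether enforces head-to-head union, the first bond joins the two alpha-carbons, the bis-benzylic 1,4-diradical closes to the all-trans array, and the appropriate enantiomer of the twofold-symmetric trans-dioxolane, whose splayed arms should fit only one helicity of the trans-diester, selects the (1S,2S,3R,4R) isomer, so that all four stereocentres are set in one event by the two bought ones.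

Step 4
Reactants: 5 cyclobutane dilactone
Product: 6 [(1S,2S,3R,4R)-3,4-bis(4-hydroxy-3,5-dimethoxyphenyl)cyclobutane-1,2-diyl]dimethanol
Conditions: LiAlH4, THF, 0 °C to rt; aq. potassium sodium tartrate work-up, pH adjusted to 6
Reagents that add atoms: none
Why: Hydride reduction of all four ester groups (two lactone carbonyls, two aryl acetates) frees the diol, both phenols and the tether in one operation, and the all-trans array cannot be lost because it is also the most stable one.

Step 5
Reactants: 6 bis-phenol diol
Product: 7 [(1S,2S,3R,4R)-3,4-bis(4-hydroxy-3,5-dimethoxyphenyl)cyclobutane-1,2-diyl]bis(methylene) diacetate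
Conditions: immobilised Candida antarctica lipase B, vinyl acetate, THF, 40 °C
Reagents that add atoms: vinyl acetate, C=COC(C)=O
Why: Lipase-catalysed irreversible transesterification, in which the acyl-enzyme is attacked by primary aliphatic alcohols but not by the hindered, weakly nucleophilic 2,6-dimethoxyphenols, and tautomerisation of the released vinyl alcohol prevents the back reaction; no stereocentre is affected.

Step 6
Reactants: 7 bis-phenol diacetate
Product: 10 [(2R,3S,4S,5R)-2,5-bis(4-hydroxy-3,5-dimethoxyphenyl)oxolane-3,4-diyl]bis(methylene) diacetate, via bis(quinone methide) 8 (not isolated), via hydroxy quinone methide 9 (not isolated)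
Conditions: FeCl3·6H2O (2.2 equiv), acetone/H2O 3:1, argon, slow addition of 7 to the oxidant at 0 °C, then rt until the epimer composition no longer changes; NaH2PO4/Na2HPO4 buffer (pH 7) quench
Reagents that add atoms: water, O
Why: Trivalent iron oxidises a syringyl phenol of 7 to its phenoxyl radical, the spin at the para carbon induces beta-scission of the strained, doubly benzylic C3–C4 bond (cyclobutane numbering), and the p-hydroxybenzyl radical so formed is oxidised at once, which gives bis(p-quinone methide) 8 with the two CH(CH2OAc) stereocentres untouched. Water then adds 1,6 to one methide carbon (9) and the new benzylic hydroxyl closes on the other methide carbon by a 5-exo-trig oxa-1,6-addition, so that in sum one oxygen atom is inserted and the four-membered carbocycle is enlarged to the oxolane. The closest known reaction types are the oxidative ring opening of 1,2-bis(4-hydroxyaryl)cyclobutanes to bis(quinone methides) and the hydrative cyclisation of the beta-beta-linked bis(quinone methides) that form when 4-propenylsyringol or sinapyl acetate is dimerised by one-electron oxidants in wet solvents. C2 and C5 (oxolane numbering) are controlled by C3 and C4: the ring closure must use the methide face that looks towards the chain, which, with the adjacent ring hydrogen held in the methide plane by allylic 1,3-strain, puts that aryl group trans to its neighbouring CH2OAc, whereas the centre made by the intermolecular water addition is not trusted kinetically but corrected by equilibration, since syringyl-type p-hydroxybenzyl ethers re-ionise in the HCl-containing medium and the all-trans isomer is the most stable diastereomer. The step needs cleavage of the diaryl C–C bond in preference to benzylic C–H oxidation and to cycloreversion, which ring strain, the two para hydroxyl groups and the slow addition of 7 to an excess of soluble oxidant should secure. It also needs closure through the water-derived oxygen alone, which the two acetates secure, since free CH2OH groups would close to the furofuran instead.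

Step 7
Reactants: 10 oxolane diacetate
Product: 11 [(2R,3S,4S,5R)-2,5-bis(4-hydroxy-3,5-dimethoxyphenyl)oxolane-3,4-diyl]dimethanol (target)
Conditions: K2CO3 (cat.), MeOH, argon, 0 °C to rt; NH4Cl quench
Reagents that add atoms: none
Why: Base-catalysed transesterification (Zemplén-type methanolysis) removes both primary acetates, whereas the benzylic ether bonds of the oxolane do not ionise under cold, mildly basic conditions, so that no stereocentre is touched and acid, which could reroute the free diol to a furofuran, is avoided.

Compound list
1 | sinapic acid, (E)-3-(4-hydroxy-3,5-dimethoxyphenyl)prop-2-enoic acid | COc1cc(/C=C/C(=O)O)cc(OC)c1O | starting material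
2 | (E)-3-(4-acetoxy-3,5-dimethoxyphenyl)prop-2-enoic acid | COc1cc(/C=C/C(=O)O)cc(OC)c1OC(C)=O | intermediate
3 | trans-2,2-dimethyl-1,3-dioxolane-4,5-dimethanol (2,3-O-isopropylidenethreitol, one enantiomer; tether stereochemistry not shown in 3–5) | CC1(C)OC(CO)C(CO)O1 | starting material
4 | (trans-2,2-dimethyl-1,3-dioxolane-4,5-diyl)bis(methylene) bis[(E)-3-(4-acetoxy-3,5-dimethoxyphenyl)prop-2-enoate] | CC1(C)OC(COC(=O)/C=C/c2cc(OC)c(OC(C)=O)c(OC)c2)C(COC(=O)/C=C/c2cc(OC)c(OC(C)=O)c(OC)c2)O1 | intermediate
5 | ten-membered dilactone of (1S,2S,3R,4R)-3,4-bis(4-acetoxy-3,5-dimethoxyphenyl)cyclobutane-1,2-dicarboxylic acid with 2,3-O-isopropylidenethreitol | COc1cc(cc(OC)c1OC(C)=O)[C@@H]1[C@@H](c2cc(OC)c(OC(C)=O)c(OC)c2)[C@@H]2C(=O)OCC3OC(C)(C)OC3COC(=O)[C@@H]12 | intermediate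
6 | [(1S,2S,3R,4R)-3,4-bis(4-hydroxy-3,5-dimethoxyphenyl)cyclobutane-1,2-diyl]dimethanol | COc1cc([C@@H]2[C@@H](c3cc(OC)c(O)c(OC)c3)[C@H](CO)[C@H]2CO)cc(OC)c1O | intermediate
7 | [(1S,2S,3R,4R)-3,4-bis(4-hydroxy-3,5-dimethoxyphenyl)cyclobutane-1,2-diyl]bis(methylene) diacetate | COc1cc([C@@H]2[C@@H](c3cc(OC)c(O)c(OC)c3)[C@H](COC(C)=O)[C@H]2COC(C)=O)cc(OC)c1O | intermediate
8 | (2S,3S)-2,3-bis[(3,5-dimethoxy-4-oxocyclohexa-2,5-dien-1-ylidene)methyl]butane-1,4-diyl diacetate | COC1=CC(C=C(OC)C1=O)=C[C@H](COC(C)=O)[C@@H](COC(C)=O)C=C1C=C(OC)C(=O)C(OC)=C1 | intermediate
9 | mono-hydrate of 8: one methide carbon is now an (R)-configured CH(OH) that bears a 4-hydroxy-3,5-dimethoxyphenyl group, the other quinone methide is intact (productive epimer drawn) | COc1cc([C@H](O)[C@H](COC(C)=O)[C@@H](COC(C)=O)C=C2C=C(OC)C(=O)C(OC)=C2)cc(OC)c1O | intermediate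
10 | [(2R,3S,4S,5R)-2,5-bis(4-hydroxy-3,5-dimethoxyphenyl)oxolane-3,4-diyl]bis(methylene) diacetate | COc1cc([C@@H]2O[C@@H](c3cc(OC)c(O)c(OC)c3)[C@H](COC(C)=O)[C@H]2COC(C)=O)cc(OC)c1O | intermediate
11 | [(2R,3S,4S,5R)-2,5-bis(4-hydroxy-3,5-dimethoxyphenyl)oxolane-3,4-diyl]dimethanol | COc1cc([C@@H]2O[C@@H](c3cc(OC)c(O)c(OC)c3)[C@H](CO)[C@H]2CO)cc(OC)c1O | target

Total step count: 7. Longest linear sequence: 7 steps (from sinapic acid).

Steps most likely to fail

**Step 6.**
- What may go wrong:
  - Fragmentation of the central C–C bond at the radical stage, with leakage of configuration.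
  - Incomplete equilibration of the centre made by the intermolecular water addition.
  - Participation of an acetate carbonyl followed by acyl migration.
  - Friedel–Crafts closure of a benzylic cation onto the neighbouring arene on long exposure to acid.
  - Over-oxidation of the product phenols.
- Fallback: it sets out from 7 and comes back at 10, and it separates the C–C cleavage from the C–O ring closure.
  - Compound 7 is oxidised with FeCl3 in dry methanol. The abundant and more nucleophilic solvent captures both methide carbons quickly and should give the isolable acyclic (2S,3S)-bis(benzylic methyl ether) F1. It forms as a mixture of benzylic epimers, which is of no consequence.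
  - In a second flask, free of oxidant, catalytic camphorsulfonic acid in MeCN/H2O re-ionises the p-hydroxybenzyl ethers. Water replaces one methoxy group and the resulting carbinol displaces the other. Closure under purely thermodynamic control should give all-trans 10.

**Step 3.**
- What may go wrong:
  - Unproductive E/Z isomerisation.
  - Closure to cis-fused isomers, because the trans-fused ten-membered dilactone is strained.
  - A weak facial bias of the tether.
  - Competing intermolecular dimerisation.
- Fallback: it sets out from 2 and comes back at 7. The tether is given up and the absolute configuration is introduced by enzymatic resolution.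
  - Compound 2 is esterified (MeOH, DCC, DMAP) to methyl (E)-O-acetylsinapate F2.
  - F2 is dimerised head-to-head at high concentration with the same iridium sensitiser to the racemic all-trans dimethyl delta-truxinate F3.
  - LiAlH4 then gives the racemic tetraol F4.
  - Acetylation with vinyl acetate and Burkholderia cepacia lipase is stopped near half conversion, so that the twofold enantiomer selection separates a diacetate from unreacted diol.
  - The (1S,2S,3R,4R) series is carried on as 7, either directly or after acetylation as in step 5.

**Step 5.**
- What may go wrong: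
  - Slow or incomplete second acylation of the beta-branched alcohol in the enzyme pocket.
  - Poor solubility of the tetraol.
- Fallback: it sets out from 6 and comes back at 7, and it uses over-protection followed by selective deprotection instead of selective protection.
  - Ac2O in pyridine gives the cyclobutane tetraacetate F5.
  - Pyrrolidine in THF at 0 °C aminolyses only the two aryl acetates, which carry the far better leaving group, and leaves the primary acetates in place.

Further compounds
F1 | step 6 | (2S,3S)-2,3-bis[(4-hydroxy-3,5-dimethoxyphenyl)(methoxy)methyl]butane-1,4-diyl diacetate (mixture of benzylic epimers) | COc1cc(C(OC)[C@H](COC(C)=O)[C@@H](COC(C)=O)C(OC)c2cc(OC)c(O)c(OC)c2)cc(OC)c1O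
F2 | step 3 | methyl (E)-3-(4-acetoxy-3,5-dimethoxyphenyl)prop-2-enoate | COC(=O)/C=C/c1cc(OC)c(OC(C)=O)c(OC)c1
F3 | step 3 | racemic dimethyl all-trans-3,4-bis(4-acetoxy-3,5-dimethoxyphenyl)cyclobutane-1,2-dicarboxylate (one enantiomer drawn) | COc1cc([C@@H]2[C@@H](c3cc(OC)c(OC(C)=O)c(OC)c3)[C@H](C(=O)OC)[C@H]2C(=O)OC)cc(OC)c1OC(C)=O
F4 | step 3 | racemic tetraol, that is 6 together with its (1R,2R,3S,4S) enantiomer (the latter is drawn) | COc1cc([C@H]2[C@H](c3cc(OC)c(O)c(OC)c3)[C@@H](CO)[C@@H]2CO)cc(OC)c1O
F5 | step 5 | [(1S,2S,3R,4R)-3,4-bis(4-acetoxy-3,5-dimethoxyphenyl)cyclobutane-1,2-diyl]bis(methylene) diacetate | COc1cc([C@@H]2[C@@H](c3cc(OC)c(OC(C)=O)c(OC)c3)[C@H](COC(C)=O)[C@H]2COC(C)=O)cc(OC)c1OC(C)=O
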